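The gamma flask could not be read at 40 min, because its readings stop at 12.0 min, so I needed a number that would carry past the last reading.

| flask | starting material | remark | time |
|---|---|---|---|
| gamma | 2 M | the very flask that is asked about, followed so far |  |
| epsilon | 1.3 M | run made earlier |  |
| flask | 2.0 M |  | 40 min |

| run | time / min | isomer of the product B / % | target / % | isomer of the product A / % | starting material / % |
|---|---|---|---|---|---|
| gamma | 1.50 | 44 | 11 | 5 | 34 |
| gamma | 3.00 | 57 | 15 | 6 | 17 |
| gamma | 5.00 | 62 | 16 | 9 | 16 |
| gamma | 6.00 | 62 | 17 | 12 | 15 |
| gamma | 8.00 | 62 | 19 | 7 | 15 |
| gamma | 10.0 | 63 | 17 | 9 | 13 |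
| gamma | 12.0 | 59 | 21 | 8 | 13 |
| epsilon | 0.833 | 33 | 7 | 2 | 55 |
| epsilon | 2.50 | 53 | 11 | 8 | 24 |
| epsilon | 5.00 | 60 | 15 | 9 | 14 |
| epsilon | 6.00 | 62 | 16 | 9 | 17 |
| epsilon | 10.0 | 60 | 20 | 6 | 13 |
| epsilon | 12.0 | 58 | 19 | 8 | 13 |
| epsilon | 15.0 | 60 | 17 | 8 | 14 |

(readings scatter by 2 percentage points)

- percent here means starting material units held: one idle adduct counts as two
- what is said of target includes idle adduct
- the numbers in the tables scatter by 2 percentage points (one standard deviation)
- steps that have been proposed: isomer of the product A <-> isomer of the product B; starting material + target <-> idle adduct; isomer of the product B <-> starting material; target <-> isomer of the product A; starting material <-> target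
- in an amount of target, one idle adduct counts as one target
- a reading or a percentage of starting material is of its free form alone

- the species in which most of what was charged as starting material, at 40 min sits (target / isomer of the product A / isomer of the product B / starting material)
- the largest share itself, whichever of these holds it, in percent of the starting material charged

In the gamma flask, isomer of the product B read 62 % at 5.00 min and 59 % at 12.0 min. I therefore treated the flat stretch as an equilibrium, a case of thermodynamic control. I kept 58.4 % as the plateau share, the fraction of the summed last readings that sits in isomer of the product B, a sum that counts idle adduct once, through target. To test whether this one number was enough, I took it from the epsilon run's last reading, at 1.3 M against 2 M. That gave 60.6 %, a gap of 2.2 percentage points beside a scatter of 2 points. So I committed to isomer of the product B at about the gamma value.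

The forecast named isomer of the product B at 60 %, 1.6 points above my number, and read the flat stretch as “true equilibrium rather than a slow crawl”.

The flask gave isomer of the product B at 57.4 %, with target at 19.0 %.

    isomer of the product A ⇌ isomer of the product B (K = 6.00, k = 0.00200 s⁻¹)
    starting material + target ⇌ idle adduct, settled at all times (K = 0.300 M⁻¹)
    isomer of the product B ⇌ starting material (k = 0.00210 s⁻¹)
    target ⇌ isomer of the product A (K = 0.540, k = 0.0190 s⁻¹)
    starting material ⇌ target (K = 1.40, k = 0.00300 s⁻¹)

The plateau share of 58.4 % stood 1 point above the share of isomer of the product B in the asked flask. On the neighbour flask, charged with 1.2 M at the same time, the same share stood 0.4 points above the 58.0 % of isomer of the product B found there. That neighbour flask held idle adduct at 1.65 %, against 2.69 % in the asked flask.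

The numbers in the tables come from a simulation on assumed constants; noise was put on by code.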